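The route disconnects ring B (the pyran) of the 2H-chromene at O1–C2 together with the C1'–C2' bond of the side chain. The key step exploits the fully substituted C2 of ring B, which is bonded to O1, to a methyl group and to the C1' methylene that continues into the E C2'=C3' alkene. A ligand-controlled oxypalladation of a 1,1-disubstituted alkene, terminated by Heck capture of 2-methylbut-3-en-2-ol, closes ring B as a chroman, sets C2 and attaches the complete hydroxylated side chain in one operation. The precursor is a 3-hydroxybenzaldehyde with a 3-methylbut-3-enyl arm at C2 and a SEM-protected oxygen at C4.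

Key step: step 4

Remark: chromene numbering is used (ring A benzo, ring B pyran, ring C the 2,4-dihydroxyphenyl ring; primed atoms count the side chain from C2). SEM = [2-(trimethylsilyl)ethoxy]methyl. The target is (2R). The (S,S) ligand is assumed to give the required sense at C2 by analogy with acrylate acceptors in this reaction class; should the sense be opposite, the enantiomeric ligand is used and nothing else changes.

Step 1
Reactants: 1 2-bromo-3-hydroxy-4-methoxybenzaldehyde (2-bromoisovanillin)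
Product: 2 2-bromo-3,4-dihydroxybenzaldehyde
Conditions: BBr3 (2.5 equiv), CH2Cl2, −78 °C to rt; then H2O
Reagents that add atoms: none
Why: Lewis acid ether cleavage, in which BBr3 coordinates the methoxy oxygen and bromide removes the methyl group by SN2 attack while the aryl bromide and the aldehyde are left alone at low temperature.

Step 2
Reactants: 2 2-bromo-3,4-dihydroxybenzaldehyde
Product: 3 2-bromo-3-hydroxy-4-(SEM-oxy)benzaldehyde
Conditions: SEMCl (1.05 equiv), K2CO3 (1.1 equiv), DMF, 0 °C
Reagents that add atoms: 2-(trimethylsilyl)ethoxymethyl chloride (SEMCl), C[Si](C)(C)CCOCCl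
Why: Williamson-type O-alkylation under acidity control, since the hydroxyl para to the formyl group is the more acidic and less hindered one, so one equivalent of base should protect O4 and leave the bromine-flanked O3 hydroxyl free.

Step 3
Reactants: 3 2-bromo-3-hydroxy-4-(SEM-oxy)benzaldehyde; 4 4-bromo-2-methylbut-1-ene
Product: 6 3-hydroxy-2-(3-methylbut-3-en-1-yl)-4-(SEM-oxy)benzaldehyde, via 3-methylbut-3-enylzinc bromide 5 (not isolated)
Conditions: 4, Zn dust, LiCl, THF, 40 °C; then 3, Pd(OAc)2 (2 mol %), SPhos (4 mol %), THF, rt, slow addition of 5 (1.5 equiv)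
Reagents that add atoms: none
Why: Negishi coupling, in which an electron-rich biaryl phosphine catalyst should couple a primary alkylzinc halide with the ortho-substituted aryl bromide faster than the zinc reagent is protonated by the phenol, and alkylzinc halides do not add to the aldehyde.

Step 4
Reactants: 6 3-hydroxy-2-(3-methylbut-3-en-1-yl)-4-(SEM-oxy)benzaldehyde; 7 2-methylbut-3-en-2-ol
Product: 8 (2S)-2-[(2E)-4-hydroxy-4-methylpent-2-en-1-yl]-2-methyl-8-(SEM-oxy)chroman-5-carbaldehyde
Conditions: Pd(OCOCF3)2 (10 mol %), (S,S)-Bn-BOXAX [(aS)-2,2'-bis((4S)-4-benzyl-4,5-dihydrooxazol-2-yl)-1,1'-binaphthyl] (40 mol %), p-benzoquinone (4 equiv), 7 (10 equiv), CH2Cl2, rt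
Reagents that add atoms: none
Why: Proposed new method: the chiral complex of divalent palladium binds the 1,1-disubstituted alkene of 6, the C3 hydroxyl of the benzaldehyde (the future O1) attacks the internal alkene carbon to form O1–C2, and the resulting C1' σ-alkylpalladium, which has no β-hydrogen because C2 is quaternary, inserts the vinyl group of 7 at its terminal carbon (C1'–C2' bond) before β-hydride elimination from C2' releases the E C2'=C3' alkene and p-benzoquinone returns zerovalent palladium to the divalent state. The closest known reaction type is the enantioselective domino Wacker–Heck synthesis of 2-methyl-2-(alkenylmethyl)chromans with acrylate or vinyl ketone acceptors; the new element is the unactivated tertiary allylic alcohol acceptor, which is expected to insert because the trifluoroacetate catalyst is electrophilic, because this alcohol inserts at its terminal carbon in ordinary Heck arylations, and because the alkylpalladium has no faster exit. Ring B closes in the 6-exo-trig mode. The new stereocentre C2 is under catalyst control: the bis(oxazoline) biaryl ligand differentiates the enantiotopic faces of an alkene whose methyl and arylethyl substituents differ clearly, and the substrate has no other stereocentre. The step needs facial selectivity (ligand), Heck capture in preference to protodepalladation (excess 7, no β-hydrogen at C1'), a single direction of β-elimination (C4' is fully substituted, so only C2'–H is available and the alcohol cannot isomerise to a carbonyl compound) and a single nucleophile (SEM blocks O4, so only the C3 hydroxyl can cyclise).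

Step 5
Reactants: 8 (2S)-2-[(2E)-4-hydroxy-4-methylpent-2-en-1-yl]-2-methyl-8-(SEM-oxy)chroman-5-carbaldehyde
Product: 9 (2S)-2-methyl-2-[(2E)-4-methyl-4-(triethylsilyloxy)pent-2-en-1-yl]-8-(SEM-oxy)chroman-5-carbaldehyde
Conditions: Et3SiOTf (1.3 equiv), 2,6-lutidine (2 equiv), CH2Cl2, −78 °C
Reagents that add atoms: triethylsilyl trifluoromethanesulfonate, CC[Si](CC)(CC)OS(=O)(=O)C(F)(F)F
Why: Silylation of a tertiary alcohol with a silyl triflate and a hindered pyridine base is fast at low temperature, leaves the non-enolisable aldehyde and the SEM acetal untouched, and masks the ionisable tertiary allylic alcohol for the hot oxidation that follows.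

Step 6
Reactants: 9 (2S)-2-methyl-2-[(2E)-4-methyl-4-(triethylsilyloxy)pent-2-en-1-yl]-8-(SEM-oxy)chroman-5-carbaldehyde
Product: 10 (2R)-2-methyl-2-[(2E)-4-methyl-4-(triethylsilyloxy)pent-2-en-1-yl]-8-(SEM-oxy)-2H-chromene-5-carbaldehyde
Conditions: DDQ (2 equiv), 1,4-dioxane, 80 °C, dark
Reagents that add atoms: none
Why: DDQ dehydrogenation, in which hydride abstraction from benzylic C4 gives a cation stabilised by O1 through C8a and loss of a C3 proton gives the C3=C4 alkene, with no bond to C2 touched (the descriptor changes from S to R only because C3 becomes sp2).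

Step 7
Reactants: 11 1-(2,4-dihydroxyphenyl)ethanone (2,4-dihydroxyacetophenone)
Product: 12 1-[2,4-bis(SEM-oxy)phenyl]ethanone
Conditions: NaH (2.2 equiv), SEMCl (2.3 equiv), DMF, 0 °C to rt
Reagents that add atoms: 2-(trimethylsilyl)ethoxymethyl chloride (SEMCl), C[Si](C)(C)CCOCCl
Why: Williamson-type double O-alkylation of the sodium bis-phenoxide, for which NaH is chosen because the ortho hydroxyl is hydrogen-bonded to the ketone and is not alkylated cleanly with weaker bases.

Step 8
Reactants: 10 (2R)-2-methyl-2-[(2E)-4-methyl-4-(triethylsilyloxy)pent-2-en-1-yl]-8-(SEM-oxy)-2H-chromene-5-carbaldehyde; 12 1-[2,4-bis(SEM-oxy)phenyl]ethanone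
Product: 14 (2E)-1-[2,4-bis(SEM-oxy)phenyl]-3-{(2R)-2-methyl-2-[(2E)-4-methyl-4-(triethylsilyloxy)pent-2-en-1-yl]-8-(SEM-oxy)-2H-chromen-5-yl}prop-2-en-1-one, via aldol adduct 13 (not isolated)
Conditions: KOH (3 equiv), EtOH/THF, 0 °C to rt
Reagents that add atoms: none
Why: Claisen–Schmidt condensation, in which the non-enolisable aldehyde accepts the enolate of the methyl ketone and E1cB loss of water from aldol 13 gives the E enone, while the SEM ethers, the tertiary silyl ether and the chromene are stable to base.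

Step 9
Reactants: 14 (2E)-1-[2,4-bis(SEM-oxy)phenyl]-3-{(2R)-2-methyl-2-[(2E)-4-methyl-4-(triethylsilyloxy)pent-2-en-1-yl]-8-(SEM-oxy)-2H-chromen-5-yl}prop-2-en-1-one
Product: 15 1-[2,4-bis(SEM-oxy)phenyl]-3-{(2R)-2-methyl-2-[(2E)-4-methyl-4-(triethylsilyloxy)pent-2-en-1-yl]-8-(SEM-oxy)-2H-chromen-5-yl}propan-1-one
Conditions: [(Ph3P)CuH]6 (5 mol %), PhMe2SiH (1.5 equiv), t-BuOH (1.5 equiv), toluene, rt
Reagents that add atoms: none
Why: Copper hydride conjugate reduction, in which the phosphine copper hydride delivers hydride only to the β-carbon of the enone, tert-butanol protonates the copper enolate and the silane regenerates the hydride, so the chromene C3=C4 and the C2'=C3' alkene, neither of which is conjugated with a carbonyl group, are left alone.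

Step 10
Reactants: 15 1-[2,4-bis(SEM-oxy)phenyl]-3-{(2R)-2-methyl-2-[(2E)-4-methyl-4-(triethylsilyloxy)pent-2-en-1-yl]-8-(SEM-oxy)-2H-chromen-5-yl}propan-1-one
Product: 16 1-(2,4-dihydroxyphenyl)-3-{(2R)-8-hydroxy-2-[(2E)-4-hydroxy-4-methylpent-2-en-1-yl]-2-methyl-2H-chromen-5-yl}propan-1-one (CNP0311864.1)
Conditions: Bu4NF (12 equiv), THF/DMPU, 50 °C, dark; then aq NH4Cl
Reagents that add atoms: none
Why: Fluoride-induced desilylation, in which attack at silicon fragments each SEM group to fluorotrimethylsilane, ethene and formaldehyde and cleaves the triethylsilyl ether, under basic conditions that touch neither the tertiary allylic alcohol, the alkenes nor C2.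

Compound list
1 | 2-bromo-3-hydroxy-4-methoxybenzaldehyde (2-bromoisovanillin) | COc1ccc(C=O)c(Br)c1O | starting material
2 | 2-bromo-3,4-dihydroxybenzaldehyde | O=Cc1ccc(O)c(O)c1Br | intermediate
3 | 2-bromo-3-hydroxy-4-{[2-(trimethylsilyl)ethoxy]methoxy}benzaldehyde | O=Cc1ccc(OCOCC[Si](C)(C)C)c(O)c1Br | intermediate
4 | 4-bromo-2-methylbut-1-ene | C=C(C)CCBr | starting material
5 | 3-methylbut-3-enylzinc bromide | C=C(C)CC[Zn]Br | intermediate
6 | 3-hydroxy-2-(3-methylbut-3-en-1-yl)-4-{[2-(trimethylsilyl)ethoxy]methoxy}benzaldehyde | C=C(C)CCc1c(C=O)ccc(OCOCC[Si](C)(C)C)c1O | intermediate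
7 | 2-methylbut-3-en-2-ol | C=CC(C)(C)O | starting material
8 | (2S)-2-[(2E)-4-hydroxy-4-methylpent-2-en-1-yl]-2-methyl-8-{[2-(trimethylsilyl)ethoxy]methoxy}-3,4-dihydro-2H-chromene-5-carbaldehyde | CC(C)(O)/C=C/C[C@]1(C)CCc2c(C=O)ccc(OCOCC[Si](C)(C)C)c2O1 | intermediate
9 | (2S)-2-methyl-2-[(2E)-4-methyl-4-(triethylsilyloxy)pent-2-en-1-yl]-8-{[2-(trimethylsilyl)ethoxy]methoxy}-3,4-dihydro-2H-chromene-5-carbaldehyde | CC[Si](CC)(CC)OC(C)(C)/C=C/C[C@]1(C)CCc2c(C=O)ccc(OCOCC[Si](C)(C)C)c2O1 | intermediate
10 | (2R)-2-methyl-2-[(2E)-4-methyl-4-(triethylsilyloxy)pent-2-en-1-yl]-8-{[2-(trimethylsilyl)ethoxy]methoxy}-2H-chromene-5-carbaldehyde | CC[Si](CC)(CC)OC(C)(C)/C=C/C[C@]1(C)C=Cc2c(C=O)ccc(OCOCC[Si](C)(C)C)c2O1 | intermediate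
11 | 1-(2,4-dihydroxyphenyl)ethanone (2,4-dihydroxyacetophenone) | CC(=O)c1ccc(O)cc1O | starting material
12 | 1-(2,4-bis{[2-(trimethylsilyl)ethoxy]methoxy}phenyl)ethanone | CC(=O)c1ccc(OCOCC[Si](C)(C)C)cc1OCOCC[Si](C)(C)C | intermediate
13 | aldol adduct: 3-hydroxy-1-[2,4-bis(SEM-oxy)phenyl]-3-{(2R)-2-methyl-2-[(2E)-4-methyl-4-(triethylsilyloxy)pent-2-en-1-yl]-8-(SEM-oxy)-2H-chromen-5-yl}propan-1-one, carbinol centre not controlled | CC[Si](CC)(CC)OC(C)(C)/C=C/C[C@]1(C)C=Cc2c(C(O)CC(=O)c3ccc(OCOCC[Si](C)(C)C)cc3OCOCC[Si](C)(C)C)ccc(OCOCC[Si](C)(C)C)c2O1 | intermediate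
14 | (2E)-1-[2,4-bis(SEM-oxy)phenyl]-3-{(2R)-2-methyl-2-[(2E)-4-methyl-4-(triethylsilyloxy)pent-2-en-1-yl]-8-(SEM-oxy)-2H-chromen-5-yl}prop-2-en-1-one | CC[Si](CC)(CC)OC(C)(C)/C=C/C[C@]1(C)C=Cc2c(/C=C/C(=O)c3ccc(OCOCC[Si](C)(C)C)cc3OCOCC[Si](C)(C)C)ccc(OCOCC[Si](C)(C)C)c2O1 | intermediate
15 | 1-[2,4-bis(SEM-oxy)phenyl]-3-{(2R)-2-methyl-2-[(2E)-4-methyl-4-(triethylsilyloxy)pent-2-en-1-yl]-8-(SEM-oxy)-2H-chromen-5-yl}propan-1-one | CC[Si](CC)(CC)OC(C)(C)/C=C/C[C@]1(C)C=Cc2c(CCC(=O)c3ccc(OCOCC[Si](C)(C)C)cc3OCOCC[Si](C)(C)C)ccc(OCOCC[Si](C)(C)C)c2O1 | intermediate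
16 | 1-(2,4-dihydroxyphenyl)-3-{(2R)-8-hydroxy-2-[(2E)-4-hydroxy-4-methylpent-2-en-1-yl]-2-methyl-2H-chromen-5-yl}propan-1-one (CNP0311864.1) | CC(C)(O)/C=C/C[C@]1(C)C=Cc2c(CCC(=O)c3ccc(O)cc3O)ccc(O)c2O1 | target

Total step count: 10. Longest linear sequence: 9 steps (steps 1–6 and 8–10; step 7 is a one-step side branch).

Steps most likely to fail

Step 4. Insertion of the unactivated alkene into the hindered alkylpalladium may be too slow, so that protodepalladation or catalyst decay takes over. β-Hydroxide elimination may compete with β-hydride elimination, liberated CF3CO2H may ionise the tertiary allylic alcohol, and facial selectivity may erode with the new acceptor. The fallback uses the established acceptor class. It sets out from 6, which under the same catalyst with methyl acrylate should give methyl (2E)-4-[(2S)-5-formyl-2-methyl-8-(SEM-oxy)chroman-2-yl]but-2-enoate F1. Acetalisation of the formyl group (HC(OMe)3, pyridinium p-toluenesulfonate, MeOH, rt) should give the dimethyl acetal ester F2. Double 1,2-addition of MeLi (3 equiv, THF, −78 °C) to the ester should give the tertiary alcohol acetal F3. Mild hydrolysis (pyridinium p-toluenesulfonate, acetone/water, rt) returns the aldehyde, and the route is rejoined at 8.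

Step 6. Hydride abstraction from C4 may be sluggish because the formyl group at C5 depletes ring A. Prolonged heating then invites ionisation of the allylic silyl ether, oxidation at allylic C1', or loss of enantiomeric purity through reversible electrocyclic opening of the chromene. The fallback moves the dehydrogenation to the chalcone stage, where the C5 substituent is a vinylogous and therefore weaker acceptor and where oxidation of chromans to chromenes with DDQ is well established. It sets out from 9, which is condensed with 12 (KOH, EtOH/THF) through the aldol adduct F4 to the chroman chalcone F5. DDQ in 1,4-dioxane then dehydrogenates C3–C4, and the route is rejoined at 14.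

Step 10. Cleavage of three aryl SEM ethers may stall at the electron-rich C8 ether. The forcing conditions then needed risk hydroxymethylation of the liberated resorcinol ring C by the formaldehyde set free, and thermal racemisation of the chromene. The fallback changes the protecting-group plan for ring C. It sets out from 11, which with allyl bromide and K2CO3 in DMF at 60 °C should give 1-[2,4-bis(allyloxy)phenyl]ethanone F6. Claisen–Schmidt condensation of F6 with 10 should lead through the aldol adduct F7 to the bis(allyl) chalcone F8, and the copper hydride conjugate reduction of step 9 should give the bis(allyl) dihydrochalcone F9. Bu4NF then has to remove only one SEM group and the silyl ether while ring C is still masked, giving the bis(allyl) ether diol F10. A neutral deallylation (Pd(PPh3)4, K2CO3, MeOH, rt, zerovalent palladium with methanol as allyl acceptor) completes the sequence, and the route is rejoined at 16.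

Further compounds
F1 | step 4 | methyl (2E)-4-[(2S)-5-formyl-2-methyl-8-{[2-(trimethylsilyl)ethoxy]methoxy}-3,4-dihydro-2H-chromen-2-yl]but-2-enoate | COC(=O)/C=C/C[C@]1(C)CCc2c(C=O)ccc(OCOCC[Si](C)(C)C)c2O1
F2 | step 4 | methyl (2E)-4-[(2S)-5-(dimethoxymethyl)-2-methyl-8-{[2-(trimethylsilyl)ethoxy]methoxy}-3,4-dihydro-2H-chromen-2-yl]but-2-enoate | COC(=O)/C=C/C[C@]1(C)CCc2c(C(OC)OC)ccc(OCOCC[Si](C)(C)C)c2O1
F3 | step 4 | (3E)-5-[(2S)-5-(dimethoxymethyl)-2-methyl-8-{[2-(trimethylsilyl)ethoxy]methoxy}-3,4-dihydro-2H-chromen-2-yl]-2-methylpent-3-en-2-ol | CC(C)(O)/C=C/C[C@]1(C)CCc2c(C(OC)OC)ccc(OCOCC[Si](C)(C)C)c2O1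
F4 | step 6 | aldol adduct: 3-hydroxy-1-[2,4-bis(SEM-oxy)phenyl]-3-{(2S)-2-methyl-2-[(2E)-4-methyl-4-(triethylsilyloxy)pent-2-en-1-yl]-8-(SEM-oxy)chroman-5-yl}propan-1-one, carbinol centre not controlled | CC[Si](CC)(CC)OC(C)(C)/C=C/C[C@]1(C)CCc2c(C(O)CC(=O)c3ccc(OCOCC[Si](C)(C)C)cc3OCOCC[Si](C)(C)C)ccc(OCOCC[Si](C)(C)C)c2O1
F5 | step 6 | (2E)-1-[2,4-bis(SEM-oxy)phenyl]-3-{(2S)-2-methyl-2-[(2E)-4-methyl-4-(triethylsilyloxy)pent-2-en-1-yl]-8-(SEM-oxy)chroman-5-yl}prop-2-en-1-one | CC[Si](CC)(CC)OC(C)(C)/C=C/C[C@]1(C)CCc2c(/C=C/C(=O)c3ccc(OCOCC[Si](C)(C)C)cc3OCOCC[Si](C)(C)C)ccc(OCOCC[Si](C)(C)C)c2O1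
F6 | step 10 | 1-[2,4-bis(prop-2-en-1-yloxy)phenyl]ethanone | CC(=O)c1ccc(OCC=C)cc1OCC=C
F7 | step 10 | aldol adduct: 3-hydroxy-1-[2,4-bis(allyloxy)phenyl]-3-{(2R)-2-methyl-2-[(2E)-4-methyl-4-(triethylsilyloxy)pent-2-en-1-yl]-8-(SEM-oxy)-2H-chromen-5-yl}propan-1-one, carbinol centre not controlled | CC[Si](CC)(CC)OC(C)(C)/C=C/C[C@]1(C)C=Cc2c(C(O)CC(=O)c3ccc(OCC=C)cc3OCC=C)ccc(OCOCC[Si](C)(C)C)c2O1
F8 | step 10 | (2E)-1-[2,4-bis(allyloxy)phenyl]-3-{(2R)-2-methyl-2-[(2E)-4-methyl-4-(triethylsilyloxy)pent-2-en-1-yl]-8-(SEM-oxy)-2H-chromen-5-yl}prop-2-en-1-one | CC[Si](CC)(CC)OC(C)(C)/C=C/C[C@]1(C)C=Cc2c(/C=C/C(=O)c3ccc(OCC=C)cc3OCC=C)ccc(OCOCC[Si](C)(C)C)c2O1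
F9 | step 10 | 1-[2,4-bis(allyloxy)phenyl]-3-{(2R)-2-methyl-2-[(2E)-4-methyl-4-(triethylsilyloxy)pent-2-en-1-yl]-8-(SEM-oxy)-2H-chromen-5-yl}propan-1-one | CC[Si](CC)(CC)OC(C)(C)/C=C/C[C@]1(C)C=Cc2c(CCC(=O)c3ccc(OCC=C)cc3OCC=C)ccc(OCOCC[Si](C)(C)C)c2O1
F10 | step 10 | 1-[2,4-bis(allyloxy)phenyl]-3-{(2R)-8-hydroxy-2-[(2E)-4-hydroxy-4-methylpent-2-en-1-yl]-2-methyl-2H-chromen-5-yl}propan-1-one | CC(C)(O)/C=C/C[C@]1(C)C=Cc2c(CCC(=O)c3ccc(OCC=C)cc3OCC=C)ccc(O)c2O1
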